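**Strategy.** The plan treats the eight hydroxyls at C3 and C5 of rings A, B, D and F, which flank the ether carbon C4 of each ring, as former formyl groups. As aldehydes they activate C4–F for mild fluoride displacement, so the four most crowded aryl ethers are made by substitution. A single peracid oxidation then exchanges all eight C–CHO bonds for C–O bonds. Its substrate is the heptameric octa-aldehyde, grown from ring A towards ring G with building blocks whose fluorodialdehyde ring is masked as a bis-acetal: inert while its phenol attacks, activated by hydrolysis afterwards.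

Key step: step 19

Remark on the chemistry: rings are lettered A to G along the target SMILES. In rings A, B, D and F, C4 is the ether carbon between the two hydroxyls and C1 is para to it. In rings C and E, C1 carries the oxygen to the preceding ring and C6 the oxygen to the following ring. The octa-aldehyde and the octaphenol of the key step were checked ring by ring against the target (eight formyl or hydroxyl positions, ten methoxy groups, six diaryl ether bonds) and need no correction. The lithium hemiaminal alkoxide of step 2 is racemic; no other compound has a stereocentre.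

**Step 1**
Reactants: 1 5-bromo-2-fluorobenzaldehyde
Product: 2 4-bromo-2-(dimethoxymethyl)-1-fluorobenzene
Conditions: HC(OMe)3, MeOH, p-TsOH (cat.), 50 °C
Reagents that add atoms: trimethyl orthoformate COC(OC)OC; methanol CO
Why: Acid-catalysed acetalisation, driven by the orthoformate as water scavenger, masks the formyl group against the amide base of step 2.

**Step 2**
Reactants: 2 4-bromo-2-(dimethoxymethyl)-1-fluorobenzene
Product: 5 5-bromo-3-(dimethoxymethyl)-2-fluorobenzaldehyde, via aryllithium 3 (not isolated), via lithium hemiaminal alkoxide 4 (not isolated)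
Conditions: LiN(iPr)2, THF, −78 °C; DMF, −78 °C; aq. NH4Cl, 0 °C
Reagents that add atoms: N,N-dimethylformamide CN(C)C=O
Why: Directed ortho-metalation and formylation: fluorine is the strongest acidifying group, so the amide base (which does not exchange bromine) should remove the one free hydrogen ortho to F, as it does in 4-bromofluorobenzene, and DMF traps the aryllithium.

**Step 3**
Reactants: 5 5-bromo-3-(dimethoxymethyl)-2-fluorobenzaldehyde
Product: 6 5-bromo-1,3-bis(dimethoxymethyl)-2-fluorobenzene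
Conditions: HC(OMe)3, MeOH, p-TsOH (cat.), 50 °C
Reagents that add atoms: trimethyl orthoformate COC(OC)OC; methanol CO
Why: A second acid-catalysed acetalisation leaves the C–F bond flanked by two acetals and therefore unactivated, which is the latent form of the electrophile used throughout.

**Step 4**
Reactants: 6 5-bromo-1,3-bis(dimethoxymethyl)-2-fluorobenzene
Product: 9 4-fluoro-3,5-bis(dimethoxymethyl)phenol, via aryllithium 7 (not isolated), via dimethyl arylboronate 8 (not isolated)
Conditions: n-BuLi, THF, −78 °C; B(OMe)3, −78 °C → rt; H2O2 (30 %), aq. NaOH, 0 °C → rt; NaH2PO4 to pH 7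
Reagents that add atoms: hydrogen peroxide OO
Why: Bromine–lithium exchange, borylation and oxidative carbon-to-oxygen shift on boron should give the phenol; lithium sits para to fluorine so no aryne can form, and the acetals tolerate the basic oxidation and neutral work-up.

**Step 5**
Reactants: 9 4-fluoro-3,5-bis(dimethoxymethyl)phenol
Product: 10 2-fluoro-5-methoxy-1,3-bis(dimethoxymethyl)benzene
Conditions: MeI, K2CO3, acetone, reflux
Reagents that add atoms: iodomethane CI
Why: Williamson methylation of an unhindered phenoxide installs the ring A methoxy group while the acetals stay untouched under base.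

**Step 6**
Reactants: 10 2-fluoro-5-methoxy-1,3-bis(dimethoxymethyl)benzene
Product: 11 2-fluoro-5-methoxybenzene-1,3-dicarbaldehyde
Conditions: HCl (1 M aq., cat.), THF, rt
Reagents that add atoms: water O
Why: Acid-catalysed acetal hydrolysis unveils the two ortho formyl groups that switch the fluoride on for substitution.

**Step 7**
Reactants: 11 2-fluoro-5-methoxybenzene-1,3-dicarbaldehyde; 9 4-fluoro-3,5-bis(dimethoxymethyl)phenol
Product: 12 2-[4-fluoro-3,5-bis(dimethoxymethyl)phenoxy]-5-methoxybenzene-1,3-dicarbaldehyde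
Conditions: K2CO3, DMF, 0 °C → rt
Reagents that add atoms: none
Why: Nucleophilic aromatic substitution (addition–elimination): only the fluoride of 11 is flanked by two formyl groups, whereas the fluoride of 9 sits between acetals, so 9 can act only as the nucleophile and no oligomer can form.

**Step 8**
Reactants: 12 2-[4-fluoro-3,5-bis(dimethoxymethyl)phenoxy]-5-methoxybenzene-1,3-dicarbaldehyde
Product: 13 2-(4-fluoro-3,5-diformylphenoxy)-5-methoxybenzene-1,3-dicarbaldehyde
Conditions: HCl (1 M aq., cat.), THF, rt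
Reagents that add atoms: water O
Why: Acetal hydrolysis under acid, where no nucleophile is present, turns ring B into the next activated fluoride.

**Step 9**
Reactants: 14 3,4,5-trimethoxyphenol
Product: 16 2-hydroxy-4,5,6-trimethoxybenzaldehyde, via iminium chloride 15 (not isolated)
Conditions: POCl3, DMF, 0 °C → rt; then H2O, 50 °C
Reagents that add atoms: N,N-dimethylformamide CN(C)C=O; water O
Why: Vilsmeier–Haack formylation of a very electron-rich phenol whose para position is blocked and whose two ortho positions are equivalent, so a single aldehyde should result.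

**Step 10**
Reactants: 16 2-hydroxy-4,5,6-trimethoxybenzaldehyde
Product: 17 2-(benzyloxy)-4,5,6-trimethoxybenzaldehyde
Conditions: BnBr, K2CO3, DMF, 50 °C
Reagents that add atoms: benzyl bromide BrCc1ccccc1
Why: Williamson benzylation fixes which catechol oxygen is protected before the second oxygen exists, so no regiochemical choice between two hydroxyls ever arises.

**Step 11**
Reactants: 17 2-(benzyloxy)-4,5,6-trimethoxybenzaldehyde
Product: 19 6-(benzyloxy)-2,3,4-trimethoxyphenol, via aryl formate 18 (not isolated)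
Conditions: mCPBA, CH2Cl2, 0 °C → rt; then K2CO3 (cat.), MeOH, rt
Reagents that add atoms: 3-chloroperbenzoic acid OOC(=O)c1cccc(Cl)c1
Why: Baeyer–Villiger (Dakin-type) oxidation: the migrating carbon has oxygen donors at both ortho positions and the para position, so aryl migration should be fast and clean, and the formate is methanolysed in the same flask.

**Step 12**
Reactants: 19 6-(benzyloxy)-2,3,4-trimethoxyphenol; 6 5-bromo-1,3-bis(dimethoxymethyl)-2-fluorobenzene
Product: 20 1-(benzyloxy)-2-[4-fluoro-3,5-bis(dimethoxymethyl)phenoxy]-3,4,5-trimethoxybenzene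
Conditions: CuI (10 mol %), picolinic acid (20 mol %), K3PO4, DMSO, 90 °C
Reagents that add atoms: none
Why: Ullmann-type diaryl ether coupling with monovalent copper and picolinic acid, a system suited to di-ortho-substituted phenols; the bromide has two free ortho positions, no aldehyde is present, and the acetal-flanked C–F is inert to the phenoxide.

**Step 13**
Reactants: 20 1-(benzyloxy)-2-[4-fluoro-3,5-bis(dimethoxymethyl)phenoxy]-3,4,5-trimethoxybenzene
Product: 21 2-[4-fluoro-3,5-bis(dimethoxymethyl)phenoxy]-3,4,5-trimethoxyphenol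
Conditions: H2 (1 atm), Pd/C (10 %), EtOAc, Et3N (trace), rt
Reagents that add atoms: none
Why: Hydrogenolysis of the aryl benzyl ether at a stage with no aldehyde in the molecule; the trace of amine keeps the medium non-acidic so the dimethyl acetals and the C–F bond should persist.

**Step 14**
Reactants: 13 2-(4-fluoro-3,5-diformylphenoxy)-5-methoxybenzene-1,3-dicarbaldehyde; 21 2-[4-fluoro-3,5-bis(dimethoxymethyl)phenoxy]-3,4,5-trimethoxyphenol
Product: 22 rings A–D bis-acetal fluoride
Conditions: K2CO3, DMF, 0 °C → rt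
Reagents that add atoms: none
Why: Nucleophilic aromatic substitution of the doubly formyl-activated fluoride of ring B by the ring C phenoxide; fluoride leaves far faster than the aryloxy group on C4 of ring A, so with one equivalent of phenol at low temperature no ether exchange is expected.

**Step 15**
Reactants: 22 rings A–D bis-acetal fluoride
Product: 23 rings A–D hexa-aldehyde fluoride
Conditions: HCl (1 M aq., cat.), THF, rt
Reagents that add atoms: water O
Why: Acetal hydrolysis activates the ring D fluoride; diaryl ethers and formyl groups are stable to dilute acid.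

**Step 16**
Reactants: 23 rings A–D hexa-aldehyde fluoride; 21 2-[4-fluoro-3,5-bis(dimethoxymethyl)phenoxy]-3,4,5-trimethoxyphenol
Product: 24 rings A–F bis-acetal fluoride
Conditions: K2CO3, DMF, 0 °C → rt
Reagents that add atoms: none
Why: The same nucleophilic aromatic substitution as in step 14, now at C4 of ring D, with the second copy of the latent block 21 supplying rings E and F.

**Step 17**
Reactants: 24 rings A–F bis-acetal fluoride
Product: 25 rings A–F octa-aldehyde fluoride
Conditions: HCl (1 M aq., cat.), THF, rt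
Reagents that add atoms: water O
Why: Acetal hydrolysis, as in steps 8 and 15, activates the last fluoride on ring F.

**Step 18**
Reactants: 25 rings A–F octa-aldehyde fluoride; 14 3,4,5-trimethoxyphenol
Product: 26 heptamer octa-aldehyde
Conditions: K2CO3, DMF, 0 °C → rt
Reagents that add atoms: none
Why: Nucleophilic aromatic substitution at C4 of ring F by an unhindered, electron-rich phenoxide completes the seven-ring skeleton with all six diaryl ether bonds in place.

**Step 19**
Reactants: 26 heptamer octa-aldehyde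
Product: 28 heptamer octaphenol decamethyl ether, via octaformate 27 (not isolated)
Conditions: mCPBA (excess), Na2HPO4, CH2Cl2, 0 °C → rt; Me2S; then K2CO3 (cat.), MeOH, Ar, 0 °C
Reagents that add atoms: 3-chloroperbenzoic acid OOC(=O)c1cccc(Cl)c1
Why: Proposed new method: each formyl carbonyl adds the peracid to a Criegee adduct, the ring carbon shifts to oxygen with loss of 3-chlorobenzoate to leave an aryl formate, and after the excess oxidant is reduced with Me2S catalytic carbonate in methanol transesterifies all eight formates, so the eight C3–O and C5–O bonds of rings A, B, D and F form in one flask. The closest known reaction type is the Baeyer–Villiger (Dakin-type) oxidation of a single ortho-aryloxybenzaldehyde made by fluoride displacement on a fluorobenzaldehyde; its eightfold use on rings that each carry two formyl groups has not been shown. No ring is closed and no stereocentre is created. The selectivity needed is aryl over hydride migration at every site, secured by the lone pair of the C4 ether oxygen ortho to each migrating carbon and by the phosphate buffer; the first shift on each ring, with the meta formyl group still present, is the slowest, and the O-formyl group it installs no longer withdraws by conjugation. Rings C, E and G carry no carbonyl group and can only undergo slower electrophilic hydroxylation, and holding the new oxygens as formates until the peracid is destroyed protects the emerging resorcinol-type rings from over-oxidation.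

**Step 20**
Reactants: 28 heptamer octaphenol decamethyl ether
Product: 29 target heptamer (CNP0292517.0)
Conditions: BBr3 (excess), CH2Cl2, −78 °C → rt; MeOH, then co-evaporation under Ar
Reagents that add atoms: none
Why: Lewis acid-mediated cleavage of aryl methyl ethers (bromide attacks the methyl group of the boron-complexed ether); diaryl ethers are inert to BBr3, and the methanol quench removes boron as volatile trimethyl borate.

**Compound list**
1 | 5-bromo-2-fluorobenzaldehyde | O=Cc1cc(Br)ccc1F | starting material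
2 | 4-bromo-2-(dimethoxymethyl)-1-fluorobenzene | COC(OC)c1cc(Br)ccc1F | intermediate
3 | [5-bromo-3-(dimethoxymethyl)-2-fluorophenyl]lithium | COC(OC)c1cc(Br)cc([Li])c1F | intermediate (not isolated)
4 | lithium [5-bromo-3-(dimethoxymethyl)-2-fluorophenyl](dimethylamino)methanolate, racemic | COC(OC)c1cc(Br)cc(C(O[Li])N(C)C)c1F | intermediate (not isolated)
5 | 5-bromo-3-(dimethoxymethyl)-2-fluorobenzaldehyde | COC(OC)c1cc(Br)cc(C=O)c1F | intermediate
6 | 5-bromo-1,3-bis(dimethoxymethyl)-2-fluorobenzene | COC(OC)c1cc(Br)cc(C(OC)OC)c1F | intermediate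
7 | [4-fluoro-3,5-bis(dimethoxymethyl)phenyl]lithium | COC(OC)c1cc([Li])cc(C(OC)OC)c1F | intermediate (not isolated)
8 | dimethyl [4-fluoro-3,5-bis(dimethoxymethyl)phenyl]boronate | COB(OC)c1cc(C(OC)OC)c(F)c(C(OC)OC)c1 | intermediate (not isolated)
9 | 4-fluoro-3,5-bis(dimethoxymethyl)phenol | COC(OC)c1cc(O)cc(C(OC)OC)c1F | intermediate
10 | 2-fluoro-5-methoxy-1,3-bis(dimethoxymethyl)benzene | COc1cc(C(OC)OC)c(F)c(C(OC)OC)c1 | intermediate
11 | 2-fluoro-5-methoxybenzene-1,3-dicarbaldehyde | COc1cc(C=O)c(F)c(C=O)c1 | intermediate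
12 | 2-[4-fluoro-3,5-bis(dimethoxymethyl)phenoxy]-5-methoxybenzene-1,3-dicarbaldehyde | COc1cc(C=O)c(Oc2cc(C(OC)OC)c(F)c(C(OC)OC)c2)c(C=O)c1 | intermediate
13 | 2-(4-fluoro-3,5-diformylphenoxy)-5-methoxybenzene-1,3-dicarbaldehyde | COc1cc(C=O)c(Oc2cc(C=O)c(F)c(C=O)c2)c(C=O)c1 | intermediate
14 | 3,4,5-trimethoxyphenol | COc1cc(O)cc(OC)c1OC | starting material
15 | (2-hydroxy-4,5,6-trimethoxybenzylidene)dimethylammonium chloride | C[N+](C)=Cc1c(O)cc(OC)c(OC)c1OC.[Cl-] | intermediate (not isolated)
16 | 2-hydroxy-4,5,6-trimethoxybenzaldehyde | COc1cc(O)c(C=O)c(OC)c1OC | intermediate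
17 | 2-(benzyloxy)-4,5,6-trimethoxybenzaldehyde | COc1cc(OCc2ccccc2)c(C=O)c(OC)c1OC | intermediate
18 | 2-(benzyloxy)-4,5,6-trimethoxyphenyl formate | COc1cc(OCc2ccccc2)c(OC=O)c(OC)c1OC | intermediate (not isolated)
19 | 6-(benzyloxy)-2,3,4-trimethoxyphenol | COc1cc(OCc2ccccc2)c(O)c(OC)c1OC | intermediate
20 | 1-(benzyloxy)-2-[4-fluoro-3,5-bis(dimethoxymethyl)phenoxy]-3,4,5-trimethoxybenzene | COc1cc(OCc2ccccc2)c(Oc2cc(C(OC)OC)c(F)c(C(OC)OC)c2)c(OC)c1OC | intermediate
21 | 2-[4-fluoro-3,5-bis(dimethoxymethyl)phenoxy]-3,4,5-trimethoxyphenol | COc1cc(O)c(Oc2cc(C(OC)OC)c(F)c(C(OC)OC)c2)c(OC)c1OC | intermediate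
22 | rings A–D bis-acetal fluoride: 2-(4-{2-[4-fluoro-3,5-bis(dimethoxymethyl)phenoxy]-3,4,5-trimethoxyphenoxy}-3,5-diformylphenoxy)-5-methoxybenzene-1,3-dicarbaldehyde | COc1cc(C=O)c(Oc2cc(C=O)c(Oc3cc(OC)c(OC)c(OC)c3Oc3cc(C(OC)OC)c(F)c(C(OC)OC)c3)c(C=O)c2)c(C=O)c1 | intermediate
23 | rings A–D hexa-aldehyde fluoride: 2-{4-[2-(4-fluoro-3,5-diformylphenoxy)-3,4,5-trimethoxyphenoxy]-3,5-diformylphenoxy}-5-methoxybenzene-1,3-dicarbaldehyde | COc1cc(C=O)c(Oc2cc(C=O)c(Oc3cc(OC)c(OC)c(OC)c3Oc3cc(C=O)c(F)c(C=O)c3)c(C=O)c2)c(C=O)c1 | intermediate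
24 | rings A–F bis-acetal fluoride: 23 with the fluorine of ring D replaced by a 2-[4-fluoro-3,5-bis(dimethoxymethyl)phenoxy]-3,4,5-trimethoxyphenoxy group | COc1cc(C=O)c(Oc2cc(C=O)c(Oc3cc(OC)c(OC)c(OC)c3Oc3cc(C=O)c(Oc4cc(OC)c(OC)c(OC)c4Oc4cc(C(OC)OC)c(F)c(C(OC)OC)c4)c(C=O)c3)c(C=O)c2)c(C=O)c1 | intermediate
25 | rings A–F octa-aldehyde fluoride: 24 with both dimethoxymethyl groups of ring F converted to formyl | COc1cc(C=O)c(Oc2cc(C=O)c(Oc3cc(OC)c(OC)c(OC)c3Oc3cc(C=O)c(Oc4cc(OC)c(OC)c(OC)c4Oc4cc(C=O)c(F)c(C=O)c4)c(C=O)c3)c(C=O)c2)c(C=O)c1 | intermediate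
26 | heptamer octa-aldehyde: 25 with the fluorine of ring F replaced by 3,4,5-trimethoxyphenoxy (ring G) | COc1cc(C=O)c(Oc2cc(C=O)c(Oc3cc(OC)c(OC)c(OC)c3Oc3cc(C=O)c(Oc4cc(OC)c(OC)c(OC)c4Oc4cc(C=O)c(Oc5cc(OC)c(OC)c(OC)c5)c(C=O)c4)c(C=O)c3)c(C=O)c2)c(C=O)c1 | intermediate
27 | heptamer octaformate: 26 with every formyl group replaced by formyloxy | COc1cc(OC=O)c(Oc2cc(OC=O)c(Oc3cc(OC)c(OC)c(OC)c3Oc3cc(OC=O)c(Oc4cc(OC)c(OC)c(OC)c4Oc4cc(OC=O)c(Oc5cc(OC)c(OC)c(OC)c5)c(OC=O)c4)c(OC=O)c3)c(OC=O)c2)c(OC=O)c1 | intermediate (not isolated)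
28 | heptamer octaphenol decamethyl ether: 26 with every formyl group replaced by hydroxyl | COc1cc(O)c(Oc2cc(O)c(Oc3cc(OC)c(OC)c(OC)c3Oc3cc(O)c(Oc4cc(OC)c(OC)c(OC)c4Oc4cc(O)c(Oc5cc(OC)c(OC)c(OC)c5)c(O)c4)c(O)c3)c(O)c2)c(O)c1 | intermediate
29 | target heptamer: 28 with all ten methoxy groups replaced by hydroxyl | Oc1cc(O)c(Oc2cc(O)c(Oc3cc(O)c(O)c(O)c3Oc3cc(O)c(Oc4cc(O)c(O)c(O)c4Oc4cc(O)c(Oc5cc(O)c(O)c(O)c5)c(O)c4)c(O)c3)c(O)c2)c(O)c1 | target

**Totals.** 20 steps in all; the longest linear sequence is 15 steps (steps 1–8, then 14–20).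

**Steps most likely to fail**

1. Step 19. Hydride instead of aryl migration at some of the eight sites would give carboxylic acids, most likely at the first oxidation of each diformyl ring, and partial conversion would leave mixtures that cannot be separated. The fallback uses only known chemistry by oxidising two formyl groups at a time while the chain grows; it sets out from 12 and returns at 29. On 12 only the two formyl groups of ring A are free.
   - Buffered mCPBA should give the dimer diformate F1, carbonate in methanol the dimer diol F2, MeI/K2CO3 the methylated dimer bis-acetal F3, and aqueous HCl the dimer fluorodialdehyde F4.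
   - Fluoride displacement by 21 gives the tetramer dialdehyde F5. The same four operations lead through the tetramer diformate F6, the tetramer diol F7, the methylated tetramer bis-acetal F8 and the tetramer fluorodialdehyde F9.
   - Compound 21 then gives the hexamer dialdehyde F10, followed by the hexamer diformate F11, the hexamer diol F12, the methylated hexamer bis-acetal F13 and the hexamer fluorodialdehyde F14.
   - Displacement by 14 gives the heptamer dialdehyde F15, oxidation the heptamer diformate F16, methanolysis the heptamer diol F17 and methylation the heptamer octadecamethyl ether F18, which BBr3 cleaves to 29.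

2. Step 20. Cleavage of the ten ethers may stop short, and the pyrogallol-type rings C, E and G may oxidise in air while the free polyphenol is separated from boron residues. The fallback sets out from 28 and returns at 29. After BBr3 and the methanol quench the crude product is acetylated (Ac2O, pyridine) to the octadeca-acetate F19, a neutral compound that can be chromatographed on silica and freed from under-cleaved material. Acid-catalysed methanolysis (HCl from AcCl in MeOH, under Ar) then releases 29 with only volatile by-products.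

3. Step 12. The phenoxide flanked by two oxygen substituents may couple sluggishly at 90 °C, so that reduction of the aryl bromide competes. The fallback sets out from 6 and returns at 20. Bromine–lithium exchange and B(OMe)3 with a neutral aqueous work-up give the arylboronic acid F20, which is coupled with 19 by the Chan–Lam–Evans method (divalent copper as Cu(OAc)2, pyridine, 4 Å molecular sieves, CH2Cl2, air, rt), a room-temperature oxidative coupling that tolerates di-ortho-substituted phenols.

**Further compounds**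
F1 | step 19 | dimer diformate | COc1cc(OC=O)c(Oc2cc(C(OC)OC)c(F)c(C(OC)OC)c2)c(OC=O)c1
F2 | step 19 | dimer diol | COc1cc(O)c(Oc2cc(C(OC)OC)c(F)c(C(OC)OC)c2)c(O)c1
F3 | step 19 | methylated dimer bis-acetal | COc1cc(OC)c(Oc2cc(C(OC)OC)c(F)c(C(OC)OC)c2)c(OC)c1
F4 | step 19 | dimer fluorodialdehyde | COc1cc(OC)c(Oc2cc(C=O)c(F)c(C=O)c2)c(OC)c1
F5 | step 19 | tetramer dialdehyde | COc1cc(OC)c(Oc2cc(C=O)c(Oc3cc(OC)c(OC)c(OC)c3Oc3cc(C(OC)OC)c(F)c(C(OC)OC)c3)c(C=O)c2)c(OC)c1
F6 | step 19 | tetramer diformate | COc1cc(OC)c(Oc2cc(OC=O)c(Oc3cc(OC)c(OC)c(OC)c3Oc3cc(C(OC)OC)c(F)c(C(OC)OC)c3)c(OC=O)c2)c(OC)c1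
F7 | step 19 | tetramer diol | COc1cc(OC)c(Oc2cc(O)c(Oc3cc(OC)c(OC)c(OC)c3Oc3cc(C(OC)OC)c(F)c(C(OC)OC)c3)c(O)c2)c(OC)c1
F8 | step 19 | methylated tetramer bis-acetal | COc1cc(OC)c(Oc2cc(OC)c(Oc3cc(OC)c(OC)c(OC)c3Oc3cc(C(OC)OC)c(F)c(C(OC)OC)c3)c(OC)c2)c(OC)c1
F9 | step 19 | tetramer fluorodialdehyde | COc1cc(OC)c(Oc2cc(OC)c(Oc3cc(OC)c(OC)c(OC)c3Oc3cc(C=O)c(F)c(C=O)c3)c(OC)c2)c(OC)c1
F10 | step 19 | hexamer dialdehyde | COc1cc(OC)c(Oc2cc(OC)c(Oc3cc(OC)c(OC)c(OC)c3Oc3cc(C=O)c(Oc4cc(OC)c(OC)c(OC)c4Oc4cc(C(OC)OC)c(F)c(C(OC)OC)c4)c(C=O)c3)c(OC)c2)c(OC)c1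
F11 | step 19 | hexamer diformate | COc1cc(OC)c(Oc2cc(OC)c(Oc3cc(OC)c(OC)c(OC)c3Oc3cc(OC=O)c(Oc4cc(OC)c(OC)c(OC)c4Oc4cc(C(OC)OC)c(F)c(C(OC)OC)c4)c(OC=O)c3)c(OC)c2)c(OC)c1
F12 | step 19 | hexamer diol | COc1cc(OC)c(Oc2cc(OC)c(Oc3cc(OC)c(OC)c(OC)c3Oc3cc(O)c(Oc4cc(OC)c(OC)c(OC)c4Oc4cc(C(OC)OC)c(F)c(C(OC)OC)c4)c(O)c3)c(OC)c2)c(OC)c1
F13 | step 19 | methylated hexamer bis-acetal | COc1cc(OC)c(Oc2cc(OC)c(Oc3cc(OC)c(OC)c(OC)c3Oc3cc(OC)c(Oc4cc(OC)c(OC)c(OC)c4Oc4cc(C(OC)OC)c(F)c(C(OC)OC)c4)c(OC)c3)c(OC)c2)c(OC)c1
F14 | step 19 | hexamer fluorodialdehyde | COc1cc(OC)c(Oc2cc(OC)c(Oc3cc(OC)c(OC)c(OC)c3Oc3cc(OC)c(Oc4cc(OC)c(OC)c(OC)c4Oc4cc(C=O)c(F)c(C=O)c4)c(OC)c3)c(OC)c2)c(OC)c1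
F15 | step 19 | heptamer dialdehyde | COc1cc(OC)c(Oc2cc(OC)c(Oc3cc(OC)c(OC)c(OC)c3Oc3cc(OC)c(Oc4cc(OC)c(OC)c(OC)c4Oc4cc(C=O)c(Oc5cc(OC)c(OC)c(OC)c5)c(C=O)c4)c(OC)c3)c(OC)c2)c(OC)c1
F16 | step 19 | heptamer diformate | COc1cc(OC)c(Oc2cc(OC)c(Oc3cc(OC)c(OC)c(OC)c3Oc3cc(OC)c(Oc4cc(OC)c(OC)c(OC)c4Oc4cc(OC=O)c(Oc5cc(OC)c(OC)c(OC)c5)c(OC=O)c4)c(OC)c3)c(OC)c2)c(OC)c1
F17 | step 19 | heptamer diol | COc1cc(OC)c(Oc2cc(OC)c(Oc3cc(OC)c(OC)c(OC)c3Oc3cc(OC)c(Oc4cc(OC)c(OC)c(OC)c4Oc4cc(O)c(Oc5cc(OC)c(OC)c(OC)c5)c(O)c4)c(OC)c3)c(OC)c2)c(OC)c1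
F18 | step 19 | heptamer octadecamethyl ether | COc1cc(OC)c(Oc2cc(OC)c(Oc3cc(OC)c(OC)c(OC)c3Oc3cc(OC)c(Oc4cc(OC)c(OC)c(OC)c4Oc4cc(OC)c(Oc5cc(OC)c(OC)c(OC)c5)c(OC)c4)c(OC)c3)c(OC)c2)c(OC)c1
F19 | step 20 | octadeca-acetate of 29 | CC(=O)Oc1cc(OC(C)=O)c(Oc2cc(OC(C)=O)c(Oc3cc(OC(C)=O)c(OC(C)=O)c(OC(C)=O)c3Oc3cc(OC(C)=O)c(Oc4cc(OC(C)=O)c(OC(C)=O)c(OC(C)=O)c4Oc4cc(OC(C)=O)c(Oc5cc(OC(C)=O)c(OC(C)=O)c(OC(C)=O)c5)c(OC(C)=O)c4)c(OC(C)=O)c3)c(OC(C)=O)c2)c(OC(C)=O)c1
F20 | step 12 | [4-fluoro-3,5-bis(dimethoxymethyl)phenyl]boronic acid | OB(O)c1cc(C(OC)OC)c(F)c(C(OC)OC)c1
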